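**Retrosynthetic overview**

1. The target is a (3S,4S)-trans-dibenzylbutyrolactone. Ring A is the left guaiacyl ring, ring B the phenol ring on the C3 benzyl group, ring C the arene of the dihydrobenzofuran on the C4 benzyl group, ring D the guaiacyl ring on benzofuran C2. Last events: global desilylation, preceded by formation of the ring C aryl–CH2 bond by nickel-catalysed decarboxylative coupling of aryl bromide 17 with redox-active ester 35.
2. The strategy rests on the O1–C2 bond of the dihydrobenzofuran. It joins the ring C phenol oxygen to a benzylic carbon para to the ring D phenol, so C2 can be ionised to a para-quinone methide and re-formed while C3 stays fixed. O1–C2 is therefore disconnected to the open 1,3-diol 14 and closed trans by acid.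
3. The open left arm (rings A/B) is the same unit, uncyclised, with the same (S) aryl-bearing carbon on the same ring pattern. One anti-aldol adduct (diol 13, from 5-bromo-o-vanillin, vanillin and an Evans auxiliary) therefore feeds both halves.
4. Left half: the ring B bromide becomes a benzylic bromide, which alkylates (S)-4-allylbutyrolactone 25 trans (C4 from an Evans alkylation); the allyl group is then cut down to CH2CO2H and activated as the N-acyloxyphthalimide.
5. Rings formed: the dihydrofuran ring (step 9) and the butyrolactone (step 14), in separate branches; all four arenes are bought.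

Key step: step 9

Remark: the magnesium-catalysed aldol of step 6 is taken to follow the chelate model of this auxiliary (attack anti to the benzyl group, as in its enolate alkylations), which makes (S)-4-benzyl-1,3-oxazolidin-2-one the correct antipode.

**Route**

Step 1
Reactants: 1 5-bromo-2-hydroxy-3-methoxybenzaldehyde
Product: 2 5-bromo-3-methoxy-2-[(triisopropylsilyl)oxy]benzaldehyde
Conditions: TIPSCl, imidazole, DMAP (cat.), DMF, 23 °C
Reagents that add atoms: chlorotriisopropylsilane, CC(C)[Si](Cl)(C(C)C)C(C)C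
Why: Imidazole-mediated silyl ether formation masks the acidic phenol before the Wittig reaction, and the bulky aryl TIPS ether should survive the later enolate, hydride and mild acid steps.

Step 2
Reactants: 2 5-bromo-3-methoxy-2-[(triisopropylsilyl)oxy]benzaldehyde
Product: 3 [4-bromo-2-methoxy-6-(2-methoxyethenyl)phenoxy]triisopropylsilane (E/Z mixture)
Conditions: Ph3P(CH2OMe)Cl, KOt-Bu, THF, 0 → 23 °C
Reagents that add atoms: (methoxymethyl)triphenylphosphonium chloride, COC[P+](c1ccccc1)(c1ccccc1)c1ccccc1.[Cl-]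
Why: Wittig olefination with the methoxymethylene ylide installs the one-carbon homologation handle, and the alkene geometry is immaterial because both isomers hydrolyse to the same aldehyde.

Step 3
Reactants: 3 [4-bromo-2-methoxy-6-(2-methoxyethenyl)phenoxy]triisopropylsilane
Product: 5 {5-bromo-3-methoxy-2-[(triisopropylsilyl)oxy]phenyl}acetic acid, via arylacetaldehyde 4 (not isolated)
Conditions: 2 M aq HCl, THF, 40 °C; then NaH2PO4, t-BuOH, 2-methyl-2-butene, NaClO2, 0 → 23 °C
Reagents that add atoms: water, O; sodium chlorite, [Na+].[O-]Cl=O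
Why: Acid hydrolysis of the enol ether releases the sensitive arylacetaldehyde, which is oxidised in the same flask by the Pinnick chlorite oxidation while 2-methyl-2-butene scavenges HOCl so that the electron-rich ring is not chlorinated.

Step 4
Reactants: 5 {5-bromo-3-methoxy-2-[(triisopropylsilyl)oxy]phenyl}acetic acid; 6 (S)-4-benzyl-1,3-oxazolidin-2-one
Product: 8 (4S)-4-benzyl-3-({5-bromo-3-methoxy-2-[(triisopropylsilyl)oxy]phenyl}acetyl)-1,3-oxazolidin-2-one, via mixed pivalic anhydride 7 (not isolated)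
Conditions: PivCl, Et3N, THF, −20 °C; then LiCl, 6, −20 → 23 °C
Reagents that add atoms: none
Why: N-acylation of the Evans oxazolidinone through the mixed pivalic anhydride under LiCl/Et3N activation is a standard one-pot procedure that needs no strong base and leaves the aryl silyl ether intact.

Step 5
Reactants: 9 vanillin (4-hydroxy-3-methoxybenzaldehyde)
Product: 10 3-methoxy-4-[(triisopropylsilyl)oxy]benzaldehyde
Conditions: TIPSCl, imidazole, DMF, 23 °C
Reagents that add atoms: chlorotriisopropylsilane, CC(C)[Si](Cl)(C(C)C)C(C)C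
Why: Silyl ether formation blocks the phenol, which would otherwise quench the amine base and the enolate in the aldol step.

Step 6
Reactants: 8 (4S)-4-benzyl-3-({5-bromo-3-methoxy-2-[(triisopropylsilyl)oxy]phenyl}acetyl)-1,3-oxazolidin-2-one; 10 3-methoxy-4-[(triisopropylsilyl)oxy]benzaldehyde
Product: 12 (4S)-4-benzyl-3-[(2R,3S)-2-{5-bromo-3-methoxy-2-[(triisopropylsilyl)oxy]phenyl}-3-hydroxy-3-{3-methoxy-4-[(triisopropylsilyl)oxy]phenyl}propanoyl]-1,3-oxazolidin-2-one, via trimethylsilyl ether 11 (not isolated)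
Conditions: MgCl2 (0.2 equiv), Et3N, TMSCl, EtOAc, 23 °C; then 0.5 M aq HCl, THF, 0 °C
Reagents that add atoms: none
Why: In this Evans magnesium halide-catalysed direct anti-aldol reaction, soft enolisation gives the chelated (Z)-magnesium enolate, the aldehyde adds to the face opposite the auxiliary benzyl group (C2 set as R) through a boat-like transition state (carbinol set as S, anti), TMSCl traps the aldolate to release the catalyst and block retro-aldol, and brief dilute acid cleaves only the TMS ether.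

Step 7
Reactants: 12 aldol adduct (as named in step 6)
Product: 13 (1S,2S)-2-{5-bromo-3-methoxy-2-[(triisopropylsilyl)oxy]phenyl}-1-{3-methoxy-4-[(triisopropylsilyl)oxy]phenyl}propane-1,3-diol
Conditions: LiBH4, MeOH, THF, 0 °C
Reagents that add atoms: none
Why: Reductive cleavage of the imide by LiBH4 attacks the exocyclic carbonyl selectively and should give the primary alcohol and the recovered auxiliary without touching the aryl bromide, the silyl ethers or either stereocentre.

Step 8
Reactants: 13 (1S,2S)-diol (as named in step 7)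
Product: 14 (1S,2S)-2-(5-bromo-2-hydroxy-3-methoxyphenyl)-1-(4-hydroxy-3-methoxyphenyl)propane-1,3-diol
Conditions: Bu4NF, AcOH, THF, 0 °C
Reagents that add atoms: none
Why: Fluoride cleaves the two aryl silyl ethers rapidly, and acetic acid buffering keeps the liberated electron-rich bisphenol protonated so that no stereocentre is disturbed.

Step 9
Reactants: 14 (1S,2S)-2-(5-bromo-2-hydroxy-3-methoxyphenyl)-1-(4-hydroxy-3-methoxyphenyl)propane-1,3-diol
Product: 16 [(2R,3S)-5-bromo-2-(4-hydroxy-3-methoxyphenyl)-7-methoxy-2,3-dihydro-1-benzofuran-3-yl]methanol, via para-quinone methide 15 (not isolated)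
Conditions: TsOH·H2O (0.2 equiv), MeCN (0.01 M), 23 °C
Reagents that add atoms: none
Why: Acid protonates the benzylic hydroxyl, and loss of water, pushed by the para oxygen of ring D, gives the para-quinone methide 15 (or its O-protonated form), to whose exocyclic carbon the ortho phenol oxygen of ring C adds in a 1,6-oxa-Michael addition that forms O1–C2 and restores the aromaticity of ring D. The closest known reaction is the acid-catalysed closure of 2-(2-hydroxyaryl)-1-(4-hydroxyaryl)propane-1,3-diols to trans-phenylcoumarans. The dihydrofuran ring closes in the 5-exo-trig mode. C2 is set as R by the existing C3 centre, because the aryl group takes the face anti to the C3 hydroxymethyl group in the closing transition state, and since the benzylic C–O bond can reopen under the same acid the more stable trans isomer should accumulate. The step needs the trans ring from any carbinol configuration and attack by the phenol oxygen alone: the planar intermediate erases the carbinol centre so that aldol material of either C1 configuration converges, the primary hydroxyl could only close a strained oxetane, C3 is never conjugated with the cation, and high dilution holds back intermolecular arene alkylation.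

Step 10
Reactants: 16 [(2R,3S)-5-bromo-2-(4-hydroxy-3-methoxyphenyl)-7-methoxy-2,3-dihydro-1-benzofuran-3-yl]methanol
Product: 17 (2R,3S)-5-bromo-2-{4-[(tert-butyldimethylsilyl)oxy]-3-methoxyphenyl}-3-{[(tert-butyldimethylsilyl)oxy]methyl}-7-methoxy-2,3-dihydro-1-benzofuran
Conditions: TBSCl, imidazole, DMF, 23 °C
Reagents that add atoms: tert-butylchlorodimethylsilane, CC(C)(C)[Si](C)(C)Cl
Why: Silyl ether formation at the phenol and the primary alcohol keeps both from being acylated by the active ester in the coupling and matches the fluoride-labile protection of the left half.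

Step 11
Reactants: 18 (R)-4-benzyl-1,3-oxazolidin-2-one; 19 pent-4-enoyl chloride
Product: 20 (4R)-4-benzyl-3-(pent-4-enoyl)-1,3-oxazolidin-2-one
Conditions: Et3N, DMAP (cat.), CH2Cl2, 0 → 23 °C
Reagents that add atoms: none
Why: DMAP-catalysed N-acylation of the oxazolidinone with the acid chloride is a routine way to the Evans imide.

Step 12
Reactants: 20 (4R)-4-benzyl-3-(pent-4-enoyl)-1,3-oxazolidin-2-one; 21 tert-butyl bromoacetate
Product: 23 tert-butyl (3S)-3-{[(4R)-4-benzyl-2-oxo-1,3-oxazolidin-3-yl]carbonyl}hex-5-enoate, via sodium enolate 22 (not isolated)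
Conditions: NaN(SiMe3)2, THF, −78 °C; then 21, −78 → −40 °C
Reagents that add atoms: none
Why: In this Evans asymmetric alkylation the chelated (Z)-sodium enolate is alkylated by the reactive bromoacetate on the face opposite the auxiliary benzyl group, which sets the future lactone C4 as S.

Step 13
Reactants: 23 tert-butyl (3S)-3-{[(4R)-4-benzyl-2-oxo-1,3-oxazolidin-3-yl]carbonyl}hex-5-enoate
Product: 24 tert-butyl (3S)-3-(hydroxymethyl)hex-5-enoate
Conditions: LiBH4, MeOH, Et2O, 0 °C
Reagents that add atoms: none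
Why: LiBH4 reduces the activated imide carbonyl chemoselectively in the presence of the hindered tert-butyl ester and releases the auxiliary without affecting the stereocentre.

Step 14
Reactants: 24 tert-butyl (3S)-3-(hydroxymethyl)hex-5-enoate
Product: 25 (4S)-4-(prop-2-en-1-yl)oxolan-2-one
Conditions: CF3CO2H, CH2Cl2, 23 °C
Reagents that add atoms: none
Why: Acid cleaves the tert-butyl ester with loss of isobutene and the resulting γ-hydroxy acid lactonises spontaneously (5-exo-trig) to the butyrolactone, the stereocentre taking no part.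

Step 15
Reactants: 13 (1S,2S)-diol (as named in step 7)
Product: 26 (1S,2S)-2-{5-bromo-3-methoxy-2-[(triisopropylsilyl)oxy]phenyl}-1,3-bis[(tert-butyldimethylsilyl)oxy]-1-{3-methoxy-4-[(triisopropylsilyl)oxy]phenyl}propane
Conditions: TBSOTf, 2,6-lutidine, CH2Cl2, −78 → 0 °C
Reagents that add atoms: tert-butyldimethylsilyl trifluoromethanesulfonate, CC(C)(C)[Si](C)(C)OS(=O)(=O)C(F)(F)F
Why: The silyl triflate silylates both the primary and the hindered benzylic hydroxyl at low temperature, and the lutidine buffer keeps the electron-rich benzylic carbinol from ionising.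

Step 16
Reactants: 26 bis-TBS ether (as named in step 15)
Product: 29 ArL–CH2OH, where ArL is 3-[(1S,2S)-1,3-bis{[tert-butyldimethylsilyl]oxy}-1-{3-methoxy-4-[(triisopropylsilyl)oxy]phenyl}propan-2-yl]-5-methoxy-4-[(triisopropylsilyl)oxy]phenyl, via aryllithium 27 (not isolated), via benzaldehyde 28 (not isolated)
Conditions: t-BuLi (2.1 equiv), THF, −78 °C; DMF, −78 → 0 °C; then MeOH, NaBH4, 0 °C
Reagents that add atoms: N,N-dimethylformamide, CN(C)C=O
Why: Bromine–lithium exchange is far faster than any deprotonation at −78 °C, the aryllithium is formylated by DMF (Bouveault formylation) and the aldehyde is reduced in the same flask by NaBH4 to the benzylic alcohol.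

Step 17
Reactants: 29 ArL–CH2OH
Product: 30 ArL–CH2Br (benzylic bromide of the left half)
Conditions: CBr4, PPh3, CH2Cl2, 0 °C
Reagents that add atoms: tetrabromomethane, BrC(Br)(Br)Br
Why: Appel bromination converts the unhindered primary benzylic alcohol into the bromide under neutral conditions that the four silyl ethers tolerate.

Step 18
Reactants: 25 (4S)-4-(prop-2-en-1-yl)oxolan-2-one; 30 ArL–CH2Br
Product: 32 (3S,4S)-3-(ArL-methyl)-4-(prop-2-en-1-yl)oxolan-2-one, via lithium enolate 31 (not isolated)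
Conditions: 25 (1.5 equiv), LiN(SiMe3)2, THF, −78 °C; then 30, DMPU, −78 → −30 °C
Reagents that add atoms: none
Why: The lithium enolate of the 4-substituted butyrolactone is alkylated by the benzylic bromide anti to the C4 allyl group, which sets C3 as S and gives the trans-3,4-disubstituted lactone, the standard stereocontrol of dibenzylbutyrolactone lignan synthesis.

Step 19
Reactants: 32 (3S,4S)-3-(ArL-methyl)-4-(prop-2-en-1-yl)oxolan-2-one
Product: 33 2-[(3S,4S)-4-(ArL-methyl)-5-oxooxolan-3-yl]acetaldehyde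
Conditions: OsO4 (2 mol %), NaIO4, 2,6-lutidine, dioxane–H2O (3:1), 23 °C
Reagents that add atoms: osmium tetroxide, O=[Os](=O)(=O)=O; sodium periodate, [Na+].[O-]I(=O)(=O)=O
Why: Lemieux–Johnson cleavage (catalytic dihydroxylation, then periodate scission) shortens the terminal alkene to the aldehyde without attacking the silylated electron-rich arenes.

Step 20
Reactants: 33 2-[(3S,4S)-4-(ArL-methyl)-5-oxooxolan-3-yl]acetaldehyde
Product: 34 2-[(3S,4S)-4-(ArL-methyl)-5-oxooxolan-3-yl]acetic acid
Conditions: NaClO2, NaH2PO4, 2-methyl-2-butene, t-BuOH–H2O, 0 → 23 °C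
Reagents that add atoms: sodium chlorite, [Na+].[O-]Cl=O
Why: Pinnick oxidation takes the aldehyde to the acid under weakly acidic buffered conditions that epimerise neither lactone centre and do not ionise the silylated benzylic carbinol.

Step 21
Reactants: 34 2-[(3S,4S)-4-(ArL-methyl)-5-oxooxolan-3-yl]acetic acid
Product: 35 1,3-dioxoisoindolin-2-yl 2-[(3S,4S)-4-(ArL-methyl)-5-oxooxolan-3-yl]acetate
Conditions: N-hydroxyphthalimide, N,N′-diisopropylcarbodiimide, DMAP (cat.), CH2Cl2, 23 °C
Reagents that add atoms: N-hydroxyphthalimide, O=C1N(O)C(=O)c2ccccc12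
Why: Carbodiimide (Steglich-type) esterification with N-hydroxyphthalimide gives the redox-active ester needed for decarboxylative coupling.

Step 22
Reactants: 35 redox-active ester (as named in step 21); 17 silylated aryl bromide (as named in step 10)
Product: 36 hexasilyl ether of the target: (3S,4S)-3-(ArL-methyl)-4-{[(2R,3S)-2-{4-[(tert-butyldimethylsilyl)oxy]-3-methoxyphenyl}-3-{[(tert-butyldimethylsilyl)oxy]methyl}-7-methoxy-2,3-dihydro-1-benzofuran-5-yl]methyl}oxolan-2-one
Conditions: NiBr2·glyme (20 mol %), 4,4′-di-tert-butyl-2,2′-bipyridine (20 mol %), Zn, DMA, 23 °C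
Reagents that add atoms: none
Why: In this nickel-catalysed decarboxylative cross-electrophile coupling zinc turns over the nickel catalyst, which adds oxidatively to the unhindered aryl bromide, while single-electron reduction of the N-acyloxyphthalimide and loss of CO2 hand the primary CH2 group to nickel for reductive elimination, forming the ring C aryl–CH2 bond at a carbon that is not stereogenic.

Step 23
Reactants: 36 hexasilyl ether of the target
Product: 37 CNP0186558.3, (3S,4S)-3-({3-[(1S,2S)-1,3-dihydroxy-1-(4-hydroxy-3-methoxyphenyl)propan-2-yl]-4-hydroxy-5-methoxyphenyl}methyl)-4-{[(2R,3S)-2-(4-hydroxy-3-methoxyphenyl)-3-(hydroxymethyl)-7-methoxy-2,3-dihydro-1-benzofuran-5-yl]methyl}oxolan-2-one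
Conditions: Bu4NF, AcOH, THF, 0 → 40 °C
Reagents that add atoms: none
Why: Buffered fluoride removes all six silyl ethers without acid strong enough to ionise the left-arm benzylic carbinol (which would epimerise it or close a second dihydrofuran ring) and without base strong enough to open the lactone or form a quinone methide from the freed phenol.

**Compound list**

1 | 5-bromo-2-hydroxy-3-methoxybenzaldehyde | COc1cc(Br)cc(C=O)c1O | starting material
2 | 5-bromo-3-methoxy-2-[(triisopropylsilyl)oxy]benzaldehyde | COc1cc(Br)cc(C=O)c1O[Si](C(C)C)(C(C)C)C(C)C | intermediate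
3 | [4-bromo-2-methoxy-6-(2-methoxyethenyl)phenoxy]triisopropylsilane (E/Z) | COC=Cc1cc(Br)cc(OC)c1O[Si](C(C)C)(C(C)C)C(C)C | intermediate
4 | {5-bromo-3-methoxy-2-[(triisopropylsilyl)oxy]phenyl}acetaldehyde | COc1cc(Br)cc(CC=O)c1O[Si](C(C)C)(C(C)C)C(C)C | intermediate (not isolated)
5 | {5-bromo-3-methoxy-2-[(triisopropylsilyl)oxy]phenyl}acetic acid | COc1cc(Br)cc(CC(=O)O)c1O[Si](C(C)C)(C(C)C)C(C)C | intermediate
6 | (S)-4-benzyl-1,3-oxazolidin-2-one | O=C1N[C@@H](Cc2ccccc2)CO1 | starting material
7 | mixed anhydride of acid 5 with pivalic acid | COc1cc(Br)cc(CC(=O)OC(=O)C(C)(C)C)c1O[Si](C(C)C)(C(C)C)C(C)C | intermediate (not isolated)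
8 | (4S)-4-benzyl-3-({5-bromo-3-methoxy-2-[(triisopropylsilyl)oxy]phenyl}acetyl)-1,3-oxazolidin-2-one | COc1cc(Br)cc(CC(=O)N2[C@@H](Cc3ccccc3)COC2=O)c1O[Si](C(C)C)(C(C)C)C(C)C | intermediate
9 | vanillin | COc1cc(C=O)ccc1O | starting material
10 | 3-methoxy-4-[(triisopropylsilyl)oxy]benzaldehyde | COc1cc(C=O)ccc1O[Si](C(C)C)(C(C)C)C(C)C | intermediate
11 | (2R,3S) aldol adduct as its 3-O-trimethylsilyl ether | COc1cc(Br)cc([C@@H](C(=O)N2[C@@H](Cc3ccccc3)COC2=O)[C@H](O[Si](C)(C)C)c2ccc(O[Si](C(C)C)(C(C)C)C(C)C)c(OC)c2)c1O[Si](C(C)C)(C(C)C)C(C)C | intermediate (not isolated)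
12 | (4S)-4-benzyl-3-[(2R,3S)-2-{5-bromo-3-methoxy-2-[(triisopropylsilyl)oxy]phenyl}-3-hydroxy-3-{3-methoxy-4-[(triisopropylsilyl)oxy]phenyl}propanoyl]-1,3-oxazolidin-2-one | COc1cc(Br)cc([C@@H](C(=O)N2[C@@H](Cc3ccccc3)COC2=O)[C@H](O)c2ccc(O[Si](C(C)C)(C(C)C)C(C)C)c(OC)c2)c1O[Si](C(C)C)(C(C)C)C(C)C | intermediate
13 | (1S,2S)-2-{5-bromo-3-methoxy-2-[(triisopropylsilyl)oxy]phenyl}-1-{3-methoxy-4-[(triisopropylsilyl)oxy]phenyl}propane-1,3-diol | COc1cc(Br)cc([C@@H](CO)[C@H](O)c2ccc(O[Si](C(C)C)(C(C)C)C(C)C)c(OC)c2)c1O[Si](C(C)C)(C(C)C)C(C)C | intermediate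
14 | (1S,2S)-2-(5-bromo-2-hydroxy-3-methoxyphenyl)-1-(4-hydroxy-3-methoxyphenyl)propane-1,3-diol | COc1cc(Br)cc([C@@H](CO)[C@H](O)c2ccc(O)c(OC)c2)c1O | intermediate
15 | 4-[(2S)-2-(5-bromo-2-hydroxy-3-methoxyphenyl)-3-hydroxypropylidene]-2-methoxycyclohexa-2,5-dien-1-one | COC1=CC(=C[C@H](CO)c2cc(Br)cc(OC)c2O)C=CC1=O | intermediate (not isolated)
16 | [(2R,3S)-5-bromo-2-(4-hydroxy-3-methoxyphenyl)-7-methoxy-2,3-dihydro-1-benzofuran-3-yl]methanol | Brc1cc(OC)c2c(c1)[C@@H](CO)[C@H](c1ccc(O)c(OC)c1)O2 | intermediate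
17 | (2R,3S)-5-bromo-2-{4-[(tert-butyldimethylsilyl)oxy]-3-methoxyphenyl}-3-{[(tert-butyldimethylsilyl)oxy]methyl}-7-methoxy-2,3-dihydro-1-benzofuran | Brc1cc(OC)c2c(c1)[C@@H](CO[Si](C)(C)C(C)(C)C)[C@H](c1ccc(O[Si](C)(C)C(C)(C)C)c(OC)c1)O2 | intermediate
18 | (R)-4-benzyl-1,3-oxazolidin-2-one | O=C1N[C@H](Cc2ccccc2)CO1 | starting material
19 | pent-4-enoyl chloride | C=CCCC(=O)Cl | starting material
20 | (4R)-4-benzyl-3-(pent-4-enoyl)-1,3-oxazolidin-2-one | C=CCCC(=O)N1[C@H](Cc2ccccc2)COC1=O | intermediate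
21 | tert-butyl bromoacetate | CC(C)(C)OC(=O)CBr | starting material
22 | sodium (Z)-enolate of imide 20 | [Na+].[O-]/C(=C\CC=C)N1[C@H](Cc2ccccc2)COC1=O | intermediate (not isolated)
23 | tert-butyl (3S)-3-{[(4R)-4-benzyl-2-oxo-1,3-oxazolidin-3-yl]carbonyl}hex-5-enoate | C=CC[C@@H](CC(=O)OC(C)(C)C)C(=O)N1[C@H](Cc2ccccc2)COC1=O | intermediate
24 | tert-butyl (3S)-3-(hydroxymethyl)hex-5-enoate | C=CC[C@H](CO)CC(=O)OC(C)(C)C | intermediate
25 | (4S)-4-(prop-2-en-1-yl)oxolan-2-one | C=CC[C@@H]1COC(=O)C1 | intermediate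
26 | (1S,2S)-2-{5-bromo-3-methoxy-2-[(triisopropylsilyl)oxy]phenyl}-1,3-bis[(tert-butyldimethylsilyl)oxy]-1-{3-methoxy-4-[(triisopropylsilyl)oxy]phenyl}propane | COc1cc(Br)cc([C@@H](CO[Si](C)(C)C(C)(C)C)[C@H](O[Si](C)(C)C(C)(C)C)c2ccc(O[Si](C(C)C)(C(C)C)C(C)C)c(OC)c2)c1O[Si](C(C)C)(C(C)C)C(C)C | intermediate
27 | aryllithium ArL–Li from 26 | COc1cc([Li])cc([C@@H](CO[Si](C)(C)C(C)(C)C)[C@H](O[Si](C)(C)C(C)(C)C)c2ccc(O[Si](C(C)C)(C(C)C)C(C)C)c(OC)c2)c1O[Si](C(C)C)(C(C)C)C(C)C | intermediate (not isolated)
28 | ArL–CHO: 3-[(1S,2S)-1,3-bis{[tert-butyldimethylsilyl]oxy}-1-{3-methoxy-4-[(triisopropylsilyl)oxy]phenyl}propan-2-yl]-5-methoxy-4-[(triisopropylsilyl)oxy]benzaldehyde | COc1cc(C=O)cc([C@@H](CO[Si](C)(C)C(C)(C)C)[C@H](O[Si](C)(C)C(C)(C)C)c2ccc(O[Si](C(C)C)(C(C)C)C(C)C)c(OC)c2)c1O[Si](C(C)C)(C(C)C)C(C)C | intermediate (not isolated)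
29 | ArL–CH2OH (benzylic alcohol of the left half) | COc1cc(CO)cc([C@@H](CO[Si](C)(C)C(C)(C)C)[C@H](O[Si](C)(C)C(C)(C)C)c2ccc(O[Si](C(C)C)(C(C)C)C(C)C)c(OC)c2)c1O[Si](C(C)C)(C(C)C)C(C)C | intermediate
30 | ArL–CH2Br (benzylic bromide of the left half) | COc1cc(CBr)cc([C@@H](CO[Si](C)(C)C(C)(C)C)[C@H](O[Si](C)(C)C(C)(C)C)c2ccc(O[Si](C(C)C)(C(C)C)C(C)C)c(OC)c2)c1O[Si](C(C)C)(C(C)C)C(C)C | intermediate
31 | lithium (4S)-4-(prop-2-en-1-yl)-4,5-dihydrofuran-2-olate | [Li+].[O-]C1=C[C@H](CC=C)CO1 | intermediate (not isolated)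
32 | (3S,4S)-3-(ArL-methyl)-4-(prop-2-en-1-yl)oxolan-2-one | COc1cc(C[C@@H]2C(=O)OC[C@H]2CC=C)cc([C@@H](CO[Si](C)(C)C(C)(C)C)[C@H](O[Si](C)(C)C(C)(C)C)c2ccc(O[Si](C(C)C)(C(C)C)C(C)C)c(OC)c2)c1O[Si](C(C)C)(C(C)C)C(C)C | intermediate
33 | 2-[(3S,4S)-4-(ArL-methyl)-5-oxooxolan-3-yl]acetaldehyde | COc1cc(C[C@@H]2C(=O)OC[C@H]2CC=O)cc([C@@H](CO[Si](C)(C)C(C)(C)C)[C@H](O[Si](C)(C)C(C)(C)C)c2ccc(O[Si](C(C)C)(C(C)C)C(C)C)c(OC)c2)c1O[Si](C(C)C)(C(C)C)C(C)C | intermediate
34 | 2-[(3S,4S)-4-(ArL-methyl)-5-oxooxolan-3-yl]acetic acid | COc1cc(C[C@@H]2C(=O)OC[C@H]2CC(=O)O)cc([C@@H](CO[Si](C)(C)C(C)(C)C)[C@H](O[Si](C)(C)C(C)(C)C)c2ccc(O[Si](C(C)C)(C(C)C)C(C)C)c(OC)c2)c1O[Si](C(C)C)(C(C)C)C(C)C | intermediate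
35 | 1,3-dioxoisoindolin-2-yl 2-[(3S,4S)-4-(ArL-methyl)-5-oxooxolan-3-yl]acetate | COc1cc(C[C@@H]2C(=O)OC[C@H]2CC(=O)ON3C(=O)c4ccccc4C3=O)cc([C@@H](CO[Si](C)(C)C(C)(C)C)[C@H](O[Si](C)(C)C(C)(C)C)c2ccc(O[Si](C(C)C)(C(C)C)C(C)C)c(OC)c2)c1O[Si](C(C)C)(C(C)C)C(C)C | intermediate
36 | hexasilyl ether of the target (two aryl TIPS, one aryl TBS, three alkyl TBS) | COc1cc(C[C@@H]2C(=O)OC[C@H]2Cc2cc(OC)c3c(c2)[C@@H](CO[Si](C)(C)C(C)(C)C)[C@H](c2ccc(O[Si](C)(C)C(C)(C)C)c(OC)c2)O3)cc([C@@H](CO[Si](C)(C)C(C)(C)C)[C@H](O[Si](C)(C)C(C)(C)C)c2ccc(O[Si](C(C)C)(C(C)C)C(C)C)c(OC)c2)c1O[Si](C(C)C)(C(C)C)C(C)C | intermediate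
37 | CNP0186558.3 | COc1cc([C@@H](O)[C@H](CO)c2cc(C[C@@H]3C(=O)OC[C@H]3Cc3cc(OC)c4c(c3)[C@@H](CO)[C@H](c3ccc(O)c(OC)c3)O4)cc(OC)c2O)ccc1O | target

**Step count and risks**

Total step count: 23. Longest linear sequence: 15 steps (steps 1, 2, 3, 4, 6, 7, 15, 16, 17, 18, 19, 20, 21, 22, 23).

Steps most likely to fail:

Step 9 (key step). The cationic intermediate may be captured by the electron-rich arene of a second molecule (oligomerisation) or may fragment with loss of formaldehyde before the ring closes, and trans equilibration may stay incomplete. The fallback replaces ionisation by a stereospecific displacement and sets out from diol 13. The primary hydroxyl is silylated selectively (TBSCl, imidazole, CH2Cl2, 0 °C) to give the primary silyl ether F1. The two aryl silyl ethers are then cleaved selectively (Bu4NF, 2 equiv, AcOH, THF, −20 °C, where aryl silyl ethers go far faster than the alkyl TBS ether) to give the bisphenol F2. Mitsunobu closure (PPh3, diisopropyl azodicarboxylate, THF, 0 °C) lets the ortho phenol of ring C displace the activated (1S) carbinol with inversion, which gives the same (2R,3S) trans ring in the monosilylated dihydrobenzofuran F3. Silylation of the ring D phenol (TBSCl, imidazole, DMF) returns to the route at compound 17.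

Step 6. Soft enolisation and addition may be slow with the hindered ortho-silyloxy arylacetyl imide and the electron-rich aldehyde, and reversible aldolisation before silyl capture may erode the anti selectivity. The fallback sets out from imide 8 and uses a preformed enolate with an open, Lewis acid-mediated transition state. Bu2BOTf and i-Pr2NEt in CH2Cl2 at 0 °C give the dibutylboron (Z)-enolate F4, which is added at −78 °C to aldehyde 10 precomplexed with Et2AlCl. This variant is known to turn the usual syn preference of boron enolates of N-acyloxazolidinones into anti and to engage the same enolate face as the chelated magnesium enolate. Work-up with pH 7 buffer, MeOH and H2O2 returns to the route at compound 12. Should only syn material be obtained, the right-hand branch is unaffected, because step 9 erases the carbinol centre.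

Step 22. Oxidative addition of the electron-rich aryl bromide may be slow, so that the redox-active ester is consumed by reduction or alkyl–alkyl dimerisation. The fallback sets out from bromide 17 and replaces the reductive coupling of two electrophiles by a coupling with a preformed organometallic. Bromine–lithium exchange (t-BuLi, THF, −78 °C) and transmetalation with ZnCl2 give the arylzinc chloride F5. F5 is coupled with redox-active ester 35 in a decarboxylative Negishi-type reaction (NiCl2·glyme, 4,4′-di-tert-butyl-2,2′-bipyridine, THF–DMF, 23 °C) and returns to the route at compound 36.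

Further compounds
F1 | step 9 | (1S,2S)-2-{5-bromo-3-methoxy-2-[(triisopropylsilyl)oxy]phenyl}-3-[(tert-butyldimethylsilyl)oxy]-1-{3-methoxy-4-[(triisopropylsilyl)oxy]phenyl}propan-1-ol | COc1cc(Br)cc([C@@H](CO[Si](C)(C)C(C)(C)C)[C@H](O)c2ccc(O[Si](C(C)C)(C(C)C)C(C)C)c(OC)c2)c1O[Si](C(C)C)(C(C)C)C(C)C
F2 | step 9 | (1S,2S)-2-(5-bromo-2-hydroxy-3-methoxyphenyl)-3-[(tert-butyldimethylsilyl)oxy]-1-(4-hydroxy-3-methoxyphenyl)propan-1-ol | COc1cc(Br)cc([C@@H](CO[Si](C)(C)C(C)(C)C)[C@H](O)c2ccc(O)c(OC)c2)c1O
F3 | step 9 | 4-[(2R,3S)-5-bromo-3-{[(tert-butyldimethylsilyl)oxy]methyl}-7-methoxy-2,3-dihydro-1-benzofuran-2-yl]-2-methoxyphenol | Brc1cc(OC)c2c(c1)[C@@H](CO[Si](C)(C)C(C)(C)C)[C@H](c1ccc(O)c(OC)c1)O2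
F4 | step 6 | dibutylboron (Z)-enolate of imide 8 | CCCCB(CCCC)O/C(=C\c1cc(Br)cc(OC)c1O[Si](C(C)C)(C(C)C)C(C)C)N1[C@@H](Cc2ccccc2)COC1=O
F5 | step 22 | arylzinc chloride from bromide 17 | Cl[Zn]c1cc(OC)c2c(c1)[C@@H](CO[Si](C)(C)C(C)(C)C)[C@H](c1ccc(O[Si](C)(C)C(C)(C)C)c(OC)c1)O2
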